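The earlier runs and the new flask come from a simulation for an exercise; the scatter is artificial.

The question is how much product a flask with 0.01 mol% of precatalyst holds at its best within the time allowed, and when.

| setting | Thursday's | Friday's | flask |
|---|---|---|---|
| substrate | 0.12 M | 0.12 M | 0.12 M |
| precatalyst | 0.005 mol% | 0.02 mol% | 0.01 mol% |
| remark | run made earlier | run made earlier |  |
| time |  |  | 40 min |

| run | time / min | product / % | substrate / % |
|---|---|---|---|
| Thursday's | 1.33 | 4.0 | 20.9 |
| Thursday's | 3.00 | 6.1 | 9.2 |
| Thursday's | 6.00 | 7.2 | 6.4 |
| Thursday's | 12.0 | 7.0 | 2.8 |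
| Thursday's | 25.0 | 6.0 | 2.3 |
| Thursday's | 50.0 | 3.3 | 3.0 |
| Friday's | 1.33 | 10.2 | 18.7 |
| Friday's | 3.00 | 14.3 | 7.3 |
| Friday's | 6.00 | 13.9 | 6.6 |
| Friday's | 12.0 | 13.0 | 3.4 |
| Friday's | 25.0 | 8.1 | 2.3 |
| Friday's | 50.0 | 6.8 | 3.8 |

(each reading ± 1 percentage point)

- the best time, 40 min at the latest, for product
- the amount of product, in percent of the substrate charged, at that time

- the numbers in the tables scatter by 1 percentage point (one standard deviation)

Both earlier runs climb to a broad maximum and then sink, so each offers a highest reading of [product]: 7.2 % on Thursday and 14.3 % on Friday. But Friday's loading is 4.00 times Thursday's, and its highest reading is far from that many times larger. So the useful quantity is the loading exponent, the slope of ln(highest [product]) against ln(loading) at a fixed substrate charge, an apparent order in the precatalyst, which these two readings put at 0.495. Carried from Thursday's reading to this flask's loading, it gives 10.1 %, with the scatter of the readings on it. For the time, Thursday's highest reading stands at 6.00 min, and Friday's reading there, 13.9 %, lies within the scatter of its highest, so this reckoning takes 6.00 min.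

The forecast gives 10 % (8.8 % to 11.5 %) at 7 min (4 min to 13 min), close to this amount but later than this time, and its ground is that “Fourfold more precatalyst only doubles the product”.

The flask gives 11.2 % at 5.75 min.

    substrate + enzyme ⇌ complex (K = 5.40 L mol⁻¹, k = 20000 L mol⁻¹ s⁻¹)
    complex ⇌ enzyme + product (K = 0.500 M, k = 130 s⁻¹)
    2 substrate → homo dimer (k = 0.180 L mol⁻¹ s⁻¹)
    precatalyst → enzyme (k = 0.00900 s⁻¹)

The reckoned peak lies 1 percentage point below this, about the scatter of one reading. The peak stays low in this flask because substrate turns into homo dimer: this flask without that step reaches 73.0 % instead of 11.2 %, the largest single effect among the simulated runs. For a neighbour flask at 0.04 mol%, the exponent carried from Friday's reading gives 20.2 %, and that flask computes to 19.6 %.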